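**Retrosynthetic overview**

- Ring labels: C1 (stereocentre), C2, C3 (amide C=O), N4, C5–C7, N8, C9–C12, N13, C14–C16, N17. The strategy rests on the run N17–C1–C2–C3(=O) of the single 17-membered tetraaza lactam ring. This run is aspartic acid (amine N, Cα, Cβ, side-chain carbonyl) with an undecyl group in place of the α-carboxyl.
- Late disconnections, backwards: N17–CH3 by reductive methylation; N17–C16 by intramolecular reductive amination, the only ring closure (17-membered); N4–C3 by amide coupling of a Boc-β-amino acid with a linear triamine acetal.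
- C1–undecyl: nickel-catalysed enantioconvergent decarboxylative coupling of the N-hydroxyphthalimide ester of Boc-Asp(OBn)-OH with undecylzinc iodide. This step also fixes C1 as R.
- Triamine acetal: N,N'-dimethylbutane-1,4-diamine (N8, C9–C12, N13) is alkylated once with 3-chloropropanal diethyl acetal (C14–C16). It is then cyanoethylated and hydrogenated (C5–C7, N4).

Key step: step 3

Assumption: the (S,S) enantiomer of the diamine ligand is taken to deliver R at C1; a trial coupling should confirm the sense of induction, and the equally available (R,R) ligand is used if it proves opposite.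

**Step 1**
Reactants: 1 Boc-L-aspartic acid 4-benzyl ester; 2 N-hydroxyphthalimide
Product: 3 Boc-L-aspartic acid 4-benzyl ester 1-(1,3-dioxoisoindolin-2-yl) ester (S)
Conditions: DIC (1.1 equiv), DMAP (10 mol %), CH2Cl2, 0 °C to rt
Reagents that add atoms: none
Why: This is a Steglich-type carbodiimide esterification in which only the free α-carboxyl is activated and taken up by the N–OH group, the benzyl ester and Boc group are inert, and any epimerisation is harmless because this centre is erased in step 3.

**Step 2**
Reactants: 4 1-iodoundecane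
Product: 5 undecylzinc iodide (THF solution, titrated with I2 and used as such)
Conditions: Zn dust (1.5 equiv, activated with BrCH2CH2Br 5 mol % and Me3SiCl 3 mol %), THF, 40 °C
Reagents that add atoms: zinc, [Zn]
Why: Direct oxidative insertion of activated zinc into a primary C–I bond is the standard preparation of an alkylzinc iodide and should proceed cleanly on an unfunctionalised chain.

**Step 3**
Reactants: 3 Boc-L-aspartic acid 4-benzyl ester 1-(1,3-dioxoisoindolin-2-yl) ester; 5 undecylzinc iodide (1.2 equiv)
Product: 6 benzyl (R)-3-(tert-butoxycarbonylamino)tetradecanoate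
Conditions: NiBr2(glyme) (10 mol %), (S,S)-N,N'-dimethyl-1,2-diphenylethane-1,2-diamine (12 mol %), LiCl (1 equiv), DMAP (0.5 equiv), Me3SiCl (0.8 equiv), THF, 0 °C
Reagents that add atoms: none
Why: The zinc reagent reduces the diamine-bound nickel bromide to a low-valent species that passes one electron to the phthalimide ester, and N–O scission with loss of CO2 then leaves a flat, carbamate-stabilised radical at C1, so the S configuration of 3 is forgotten. Transmetalation from 5 gives a chiral undecylnickel complex that traps this radical, and reductive elimination from the resulting trivalent dialkylnickel makes the exocyclic C1–undecyl bond. The closest known reaction type is the nickel-catalysed enantioconvergent decarboxylative alkyl–alkyl (Negishi-type) coupling of redox-active esters of carbamate-protected α-amino acids with primary alkylzinc halides, and this step is a direct application of it. No ring is closed, and the one new stereocentre C1 is set as R by the ligand enantiomer, with the carbamate carbonyl available as a second contact to nickel that sharpens the facial choice. The step needs reaction at the redox-active ester only, which the low nucleophilicity and basicity of an alkylzinc iodide at 0 °C secures against the benzyl ester and the carbamate N–H. It also needs coupling to outrun β-hydride elimination towards the enecarbamate, which the bidentate diamine on nickel disfavours.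

**Step 4**
Reactants: 6 benzyl (R)-3-(tert-butoxycarbonylamino)tetradecanoate
Product: 7 (R)-3-(tert-butoxycarbonylamino)tetradecanoic acid
Conditions: H2 (1 atm), Pd/C (10 wt %), EtOAc, rt
Reagents that add atoms: none
Why: Catalytic hydrogenolysis cleaves the benzylic C–O bond only, and the Boc group and C1 are not affected.

**Step 5**
Reactants: 8 N,N'-dimethylbutane-1,4-diamine (5 equiv); 9 3-chloro-1,1-diethoxypropane
Product: 10 N-(3,3-diethoxypropyl)-N,N'-dimethylbutane-1,4-diamine
Conditions: K2CO3 (1.5 equiv), NaI (10 mol %), MeCN, 80 °C; excess 8 distilled off and reused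
Reagents that add atoms: none
Why: This is an iodide-assisted (Finkelstein) SN2 N-alkylation in which the large excess of the symmetrical diamine should make single alkylation the statistically dominant outcome, and the acetal is stable to base.

**Step 6**
Reactants: 10 N-(3,3-diethoxypropyl)-N,N'-dimethylbutane-1,4-diamine; 11 acrylonitrile (1.1 equiv)
Product: 12 3-[{4-[(3,3-diethoxypropyl)(methyl)amino]butyl}(methyl)amino]propanenitrile
Conditions: MeOH, 0 °C to rt
Reagents that add atoms: none
Why: The aza-Michael addition (cyanoethylation) can occur only at the one remaining N–H, so no selectivity question arises.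

**Step 7**
Reactants: 12 3-[{4-[(3,3-diethoxypropyl)(methyl)amino]butyl}(methyl)amino]propanenitrile
Product: 13 N-(3-aminopropyl)-N'-(3,3-diethoxypropyl)-N,N'-dimethylbutane-1,4-diamine
Conditions: H2 (5 bar), Raney Ni, NH3 (7 M in MeOH), rt
Reagents that add atoms: none
Why: Catalytic nitrile hydrogenation in the presence of ammonia, which suppresses secondary-amine formation, is the standard second half of the cyanoethylation–reduction method for adding an aminopropyl unit to a polyamine, and it leaves the acetal intact.

**Step 8**
Reactants: 7 (R)-3-(tert-butoxycarbonylamino)tetradecanoic acid; 13 N-(3-aminopropyl)-N'-(3,3-diethoxypropyl)-N,N'-dimethylbutane-1,4-diamine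
Product: 14 tert-butyl (R)-[1-({3-[{4-[(3,3-diethoxypropyl)(methyl)amino]butyl}(methyl)amino]propyl}amino)-1-oxotetradecan-3-yl]carbamate
Conditions: EDC (free base, 1.2 equiv), HOBt (1.2 equiv), CH2Cl2, 0 °C to rt
Reagents that add atoms: none
Why: In this carbodiimide/HOBt amide coupling the primary amine is the only nitrogen of 13 that can be acylated, C1 is not α to the activated carbonyl and cannot epimerise, and the carbamate on N17 keeps β-elimination from the active ester at bay.

**Step 9**
Reactants: 14 tert-butyl (R)-[1-({3-[{4-[(3,3-diethoxypropyl)(methyl)amino]butyl}(methyl)amino]propyl}amino)-1-oxotetradecan-3-yl]carbamate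
Product: 17 (8R)-1,13-dimethyl-8-undecyl-1,5,9,13-tetraazacycloheptadecan-6-one, via amino aldehyde 15 (not isolated), via macrocyclic imine 16 (not isolated)
Conditions: TFA–H2O (9:1), 0 °C to rt, evaporate cold; then i-Pr2NEt/AcOH (apparent pH about 5), 4 Å MS, ClCH2CH2Cl–MeCN (1 mM), rt, 1 h; NaBH(OAc)3 (4 equiv), rt
Reagents that add atoms: water, O (supplies the aldehyde oxygen of 15, which leaves again when 16 forms)
Why: Acidolysis removes the Boc group and hydrolyses the acetal in one operation, and an intramolecular direct reductive amination then closes the 17-membered ring at N17–C16, because imine formation is reversible and high dilution favours the monomeric cyclic imine before hydride fixes it, N8 and N13 stay protonated so that the β-amino aldehyde does not shed N13 by retro-Michael cleavage, and C1 is not touched.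

**Step 10**
Reactants: 17 (8R)-1,13-dimethyl-8-undecyl-1,5,9,13-tetraazacycloheptadecan-6-one
Product: 19 (8R)-1,9,13-trimethyl-8-undecyl-1,5,9,13-tetraazacycloheptadecan-6-one (target CNP0193618.1), via methyleneiminium ion 18 (not isolated)
Conditions: aq. HCHO (37 %, 3 equiv), AcOH, NaBH(OAc)3 (3 equiv), MeCN, rt
Reagents that add atoms: formaldehyde, C=O
Why: Reductive methylation acts on the only secondary amine N17, the amide N4–H is not alkylated, and any N17–CH2–N4 aminal that forms reversibly in the acidic medium should be drained through the iminium ion to the N-methyl product.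

**Compound list**

| No. | Name | SMILES | Role |
|---|---|---|---|
| 1 | Boc-L-aspartic acid 4-benzyl ester (S) | O=C(O)[C@H](CC(=O)OCc1ccccc1)NC(=O)OC(C)(C)C | starting material |
| 2 | N-hydroxyphthalimide | O=C1c2ccccc2C(=O)N1O | starting material |
| 3 | Boc-L-aspartic acid 4-benzyl ester 1-(1,3-dioxoisoindolin-2-yl) ester (S) | O=C(ON1C(=O)c2ccccc2C1=O)[C@H](CC(=O)OCc1ccccc1)NC(=O)OC(C)(C)C | intermediate |
| 4 | 1-iodoundecane | CCCCCCCCCCCI | starting material |
| 5 | undecylzinc iodide | CCCCCCCCCCC[Zn]I | intermediate |
| 6 | benzyl (R)-3-(tert-butoxycarbonylamino)tetradecanoate | CCCCCCCCCCC[C@H](CC(=O)OCc1ccccc1)NC(=O)OC(C)(C)C | intermediate |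
| 7 | (R)-3-(tert-butoxycarbonylamino)tetradecanoic acid | CCCCCCCCCCC[C@H](CC(=O)O)NC(=O)OC(C)(C)C | intermediate |
| 8 | N,N'-dimethylbutane-1,4-diamine | CNCCCCNC | starting material |
| 9 | 3-chloro-1,1-diethoxypropane | CCOC(CCCl)OCC | starting material |
| 10 | N-(3,3-diethoxypropyl)-N,N'-dimethylbutane-1,4-diamine | CNCCCCN(C)CCC(OCC)OCC | intermediate |
| 11 | acrylonitrile | C=CC#N | starting material |
| 12 | 3-[{4-[(3,3-diethoxypropyl)(methyl)amino]butyl}(methyl)amino]propanenitrile | N#CCCN(C)CCCCN(C)CCC(OCC)OCC | intermediate |
| 13 | N-(3-aminopropyl)-N'-(3,3-diethoxypropyl)-N,N'-dimethylbutane-1,4-diamine | NCCCN(C)CCCCN(C)CCC(OCC)OCC | intermediate |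
| 14 | tert-butyl (R)-[1-({3-[{4-[(3,3-diethoxypropyl)(methyl)amino]butyl}(methyl)amino]propyl}amino)-1-oxotetradecan-3-yl]carbamate | CCCCCCCCCCC[C@H](CC(=O)NCCCN(C)CCCCN(C)CCC(OCC)OCC)NC(=O)OC(C)(C)C | intermediate |
| 15 | (R)-3-amino-N-{3-[methyl(4-[methyl(3-oxopropyl)amino]butyl)amino]propyl}tetradecanamide (present as its ammonium salts) | CCCCCCCCCCC[C@@H](N)CC(=O)NCCCN(C)CCCCN(C)CCC=O | intermediate |
| 16 | (8R)-1,13-dimethyl-8-undecyl-1,5,9,13-tetraazacycloheptadec-9-en-6-one | CCCCCCCCCCC[C@@H]1CC(=O)NCCCN(C)CCCCN(C)CCC=N1 | intermediate |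
| 17 | (8R)-1,13-dimethyl-8-undecyl-1,5,9,13-tetraazacycloheptadecan-6-one | CCCCCCCCCCC[C@@H]1CC(=O)NCCCN(C)CCCCN(C)CCCN1 | intermediate |
| 18 | N17-methyleneiminium ion of 17 | CCCCCCCCCCC[C@@H]1CC(=O)NCCCN(C)CCCCN(C)CCC[N+]1=C | intermediate |
| 19 | (8R)-1,9,13-trimethyl-8-undecyl-1,5,9,13-tetraazacycloheptadecan-6-one | CCCCCCCCCCC[C@@H]1CC(=O)NCCCN(C)CCCCN(C)CCCN1C | target |

**Total step count:** 10.

**Longest linear sequence:** 6 steps (1, 3, 4, 8, 9, 10). The triamine branch 5, 6, 7, 8, 9, 10 is equally long.

**Steps most likely to fail**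

**Step 3.**
- What may go wrong: facial discrimination at the flat C1 radical may be eroded because the β-ester is a second Lewis-basic site that can compete with the carbamate for nickel. β-Hydride elimination or simple reduction of the radical may also consume material.
- Fallback (chiral pool instead of catalyst control): it sets out from 1, whose L configuration already has the spatial arrangement needed. The descriptor changes from S to R only because the ranking of the substituents changes.
- BH3·THF (THF, 0 °C) should reduce the free α-carboxyl selectively to benzyl (S)-3-(tert-butoxycarbonylamino)-4-hydroxybutanoate F1. Dess–Martin oxidation (CH2Cl2, 0 °C) then gives benzyl (S)-3-(tert-butoxycarbonylamino)-4-oxobutanoate F2.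
- Decyltriphenylphosphonium bromide and KN(SiMe3)2 (THF, −78 °C) furnish decylidene(triphenyl)phosphorane F3. Its Wittig reaction with F2 should give benzyl (3S,4Z)-3-(tert-butoxycarbonylamino)tetradec-4-enoate F4.
- H2 over Pd/C then saturates the alkene and cleaves the benzyl ester in one operation, and the route is rejoined at 7.

**Step 9.**
- What may go wrong: retro-Michael loss of N13 from the β-amino aldehyde, hydride reduction of the aldehyde before the ring imine has formed, and oligomerisation can each divert the ring closure.
- Fallback (closure of the same N17–C16 bond by sulfonamide alkylation, so the aldehyde need not survive): it sets out from 14. The compound is unmasked with TFA–H2O as before, and crude 15 is run at once into NaBH4 in MeOH at 0 °C. This should give (R)-3-amino-N-{3-[{4-[(3-hydroxypropyl)(methyl)amino]butyl}(methyl)amino]propyl}tetradecanamide F5.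
- 2-Nitrobenzenesulfonyl chloride (1 equiv, Et3N, CH2Cl2, 0 °C) sulfonylates the primary amine in preference to the alcohol. The product is (R)-N-{3-[{4-[(3-hydroxypropyl)(methyl)amino]butyl}(methyl)amino]propyl}-3-(2-nitrophenylsulfonylamino)tetradecanamide F6.
- A Fukuyama–Mitsunobu macrocyclisation (PPh3, DIAD, toluene–THF, 2 mM) should give (8R)-1,13-dimethyl-9-(2-nitrophenylsulfonyl)-8-undecyl-1,5,9,13-tetraazacycloheptadecan-6-one F7. An azetidinium ion formed in passing from N13 would open to the same connectivity.
- PhSH and K2CO3 in MeCN remove the sulfonyl group, and the route is rejoined at 17.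

**Step 5.**
- What may go wrong: over-alkylation to the symmetrical bis-acetal, base-induced loss of HCl from the β-chloro acetal, and a difficult separation of polar diamines may spoil the single alkylation.
- Fallback (stepwise, non-statistical assembly of the chain): it sets out from 9. A large excess of volatile methylamine in EtOH (60 °C, sealed vessel) converts 9 into 3,3-diethoxy-N-methylpropan-1-amine F8.
- Acylation with 4-chlorobutanoyl chloride (Et3N, CH2Cl2, 0 °C) gives 4-chloro-N-(3,3-diethoxypropyl)-N-methylbutanamide F9.
- Displacement of chloride with commercial 3-(methylamino)propanenitrile (K2CO3, NaI, MeCN, 60 °C) gives 4-[(2-cyanoethyl)(methyl)amino]-N-(3,3-diethoxypropyl)-N-methylbutanamide F10.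
- LiAlH4 (THF, 0 °C to reflux) reduces the amide and the nitrile together, and the route is rejoined at 13.

**Further compounds**
F1 | step 3 | benzyl (S)-3-(tert-butoxycarbonylamino)-4-hydroxybutanoate | OC[C@H](CC(=O)OCc1ccccc1)NC(=O)OC(C)(C)C
F2 | step 3 | benzyl (S)-3-(tert-butoxycarbonylamino)-4-oxobutanoate | O=C[C@H](CC(=O)OCc1ccccc1)NC(=O)OC(C)(C)C
F3 | step 3 | decylidene(triphenyl)phosphorane | CCCCCCCCCC=P(c1ccccc1)(c1ccccc1)c1ccccc1
F4 | step 3 | benzyl (3S,4Z)-3-(tert-butoxycarbonylamino)tetradec-4-enoate | CCCCCCCCC/C=C\[C@H](CC(=O)OCc1ccccc1)NC(=O)OC(C)(C)C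
F5 | step 9 | (R)-3-amino-N-{3-[{4-[(3-hydroxypropyl)(methyl)amino]butyl}(methyl)amino]propyl}tetradecanamide | CCCCCCCCCCC[C@@H](N)CC(=O)NCCCN(C)CCCCN(C)CCCO
F6 | step 9 | (R)-N-{3-[{4-[(3-hydroxypropyl)(methyl)amino]butyl}(methyl)amino]propyl}-3-(2-nitrophenylsulfonylamino)tetradecanamide | CCCCCCCCCCC[C@H](CC(=O)NCCCN(C)CCCCN(C)CCCO)NS(=O)(=O)c1ccccc1[N+](=O)[O-]
F7 | step 9 | (8R)-1,13-dimethyl-9-(2-nitrophenylsulfonyl)-8-undecyl-1,5,9,13-tetraazacycloheptadecan-6-one | CCCCCCCCCCC[C@@H]1CC(=O)NCCCN(C)CCCCN(C)CCCN1S(=O)(=O)c2ccccc2[N+](=O)[O-]
F8 | step 5 | 3,3-diethoxy-N-methylpropan-1-amine | CNCCC(OCC)OCC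
F9 | step 5 | 4-chloro-N-(3,3-diethoxypropyl)-N-methylbutanamide | ClCCCC(=O)N(C)CCC(OCC)OCC
F10 | step 5 | 4-[(2-cyanoethyl)(methyl)amino]-N-(3,3-diethoxypropyl)-N-methylbutanamide | N#CCCN(C)CCCC(=O)N(C)CCC(OCC)OCC
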